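**Retrosynthetic overview**
1. Target 25 comes from hexaacetate 24 by mild global deacetylation.
2. 24 comes from an enantioselective endo Diels–Alder reaction of two C26 chalcones, dienophile 13 and diene 23. The cyclohexene is the only ring built and it is formed last; all arene rings are bought.
3. 13 and 23 both come from prenyl ketone 7 by Claisen–Schmidt condensation with aldehydes 10 and 17; the diene of 23 is made from the prenyl group by ene oxidation and dehydration.
4. 7 comes from resorcinol by two directed ortho-metalations (prenyl bromide, then an acetyl Weinreb amide); 10 comes from resorcinol (Vilsmeier–Haack) and 17 from 4-bromophenol (Br/Li exchange, DMF).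
5. MOM ethers carry the phenols through the basic steps and are exchanged for acetates before the acid-sensitive diene and adduct appear.

Assumption: the VANOL borate is used as the enantiomer whose shielding of one enone face leads to the (1S,5S,6R) adduct; the first run shows which one that is.

**Step 1**
Reactants: 1 resorcinol
Product: 2 1,3-bis(methoxymethoxy)benzene
Conditions: NaH, MOMCl, DMF, 0 °C → rt
Reagents that add atoms: chloromethyl methyl ether (MOMCl), COCCl
Why: Williamson-type O-alkylation of the bis-phenoxide gives the bis-acetal whose two OMOM groups later direct metalation.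

**Step 2**
Reactants: 2 1,3-bis(methoxymethoxy)benzene; 3 prenyl bromide
Product: 5 1,3-bis(methoxymethoxy)-2-(3-methylbut-2-en-1-yl)benzene, via aryllithium 4 (not isolated)
Conditions: n-BuLi, THF, 0 °C → rt; then CuI (10 mol %), 3, −20 °C → rt
Reagents that add atoms: none
Why: Directed ortho-metalation puts lithium at C2 between the two OMOM groups, and the copper-catalysed SN2 alkylation of the aryllithium gives the linear prenyl arene.

**Step 3**
Reactants: 5 1,3-bis(methoxymethoxy)-2-(3-methylbut-2-en-1-yl)benzene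
Product: 7 1-[2,4-bis(methoxymethoxy)-3-(3-methylbut-2-en-1-yl)phenyl]ethan-1-one, via aryllithium 6 (not isolated)
Conditions: s-BuLi, TMEDA, THF, −78 °C; then MeC(O)N(OMe)Me, −78 → 0 °C; H2O
Reagents that add atoms: N-methoxy-N-methylacetamide, CC(=O)N(C)OC
Why: A second directed ortho-metalation at C4 (C4 and C6 are equivalent), kinetically favoured at −78 °C over deprotonation of the prenyl CH2, is followed by Weinreb amide acylation, which stops at the ketone.

**Step 4**
Reactants: 1 resorcinol
Product: 9 2,4-dihydroxybenzaldehyde, via aryl iminium chloride 8 (not isolated)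
Conditions: POCl3, DMF, MeCN, −15 → 25 °C; then H2O, 50 °C
Reagents that add atoms: N,N-dimethylformamide, CN(C)C=O; water, O
Why: Vilsmeier–Haack formylation attacks C4 of resorcinol (para to one OH, ortho to the other) and the iminium salt is hydrolysed to the aldehyde.

**Step 5**
Reactants: 9 2,4-dihydroxybenzaldehyde
Product: 10 2,4-bis(methoxymethoxy)benzaldehyde
Conditions: NaH, MOMCl, DMF, 0 °C → rt
Reagents that add atoms: chloromethyl methyl ether (MOMCl), COCCl
Why: Full deprotonation with NaH lets both phenols, including the hydrogen-bonded 2-OH, be alkylated so the aldehyde tolerates the basic aldol step.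

**Step 6**
Reactants: 7 1-[2,4-bis(methoxymethoxy)-3-(3-methylbut-2-en-1-yl)phenyl]ethan-1-one; 10 2,4-bis(methoxymethoxy)benzaldehyde
Product: 11 (E)-1-[2,4-bis(methoxymethoxy)-3-(3-methylbut-2-en-1-yl)phenyl]-3-[2,4-bis(methoxymethoxy)phenyl]prop-2-en-1-one
Conditions: KOH, EtOH/H2O, rt
Reagents that add atoms: none
Why: Claisen–Schmidt condensation of the methyl ketone with a non-enolisable aldehyde, followed by E1cB dehydration, gives the thermodynamically favoured E-enone.

**Step 7**
Reactants: 11 tetra-MOM chalcone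
Product: 12 morachalcone A, (E)-1-[2,4-dihydroxy-3-(3-methylbut-2-en-1-yl)phenyl]-3-(2,4-dihydroxyphenyl)prop-2-en-1-one
Conditions: 3 M HCl, MeOH, 45 °C, ≤ 1 h
Reagents that add atoms: none
Why: Acid-catalysed acetal methanolysis removes the four MOM groups, and the short, mild treatment spares the prenyl group from cyclising onto a neighbouring phenol.

**Step 8**
Reactants: 12 morachalcone A
Product: 13 (E)-1-[4-acetoxy-2-hydroxy-3-(3-methylbut-2-en-1-yl)phenyl]-3-(2,4-diacetoxyphenyl)prop-2-en-1-one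
Conditions: Ac2O (3.3 equiv), pyridine, CH2Cl2, 0 °C
Reagents that add atoms: acetic anhydride, CC(=O)OC(C)=O
Why: Chemoselective O-acetylation leaves the 2'-OH free because it is hydrogen-bonded to the ketone and flanked by the prenyl group, and this OH is needed for boron binding.

**Step 9**
Reactants: 14 4-bromophenol
Product: 15 1-bromo-4-(methoxymethoxy)benzene
Conditions: NaH, MOMCl, DMF, 0 °C → rt
Reagents that add atoms: chloromethyl methyl ether (MOMCl), COCCl
Why: Williamson-type MOM protection masks the acidic phenol before the organolithium step.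

**Step 10**
Reactants: 15 1-bromo-4-(methoxymethoxy)benzene
Product: 17 4-(methoxymethoxy)benzaldehyde, via aryllithium 16 (not isolated)
Conditions: n-BuLi, THF, −78 °C; then DMF, −78 °C → rt; H2O
Reagents that add atoms: N,N-dimethylformamide, CN(C)C=O
Why: Bromine–lithium exchange followed by Bouveault formylation with DMF puts the aldehyde exactly at the former C–Br position.

**Step 11**
Reactants: 7 1-[2,4-bis(methoxymethoxy)-3-(3-methylbut-2-en-1-yl)phenyl]ethan-1-one; 17 4-(methoxymethoxy)benzaldehyde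
Product: 18 (E)-1-[2,4-bis(methoxymethoxy)-3-(3-methylbut-2-en-1-yl)phenyl]-3-[4-(methoxymethoxy)phenyl]prop-2-en-1-one
Conditions: KOH, EtOH/H2O, rt
Reagents that add atoms: none
Why: Claisen–Schmidt condensation as in step 6 gives the E-chalcone.

**Step 12**
Reactants: 18 tri-MOM chalcone
Product: 19 isobavachalcone, (E)-1-[2,4-dihydroxy-3-(3-methylbut-2-en-1-yl)phenyl]-3-(4-hydroxyphenyl)prop-2-en-1-one
Conditions: 3 M HCl, MeOH, 45 °C, ≤ 1 h
Reagents that add atoms: none
Why: Acid-catalysed MOM methanolysis is carried out before the acid-labile diene exists.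

**Step 13**
Reactants: 19 isobavachalcone
Product: 20 (E)-1-[2,4-diacetoxy-3-(3-methylbut-2-en-1-yl)phenyl]-3-(4-acetoxyphenyl)prop-2-en-1-one
Conditions: Ac2O (excess), pyridine, DMAP (cat.), CH2Cl2, rt
Reagents that add atoms: acetic anhydride, CC(=O)OC(C)=O
Why: DMAP-catalysed exhaustive acetylation also caps the chelated 2'-OH, so this enone cannot bind boron and act as a dienophile later.

**Step 14**
Reactants: 20 isobavachalcone triacetate
Product: 22 (E)-1-{2,4-diacetoxy-3-[(E)-3-hydroxy-3-methylbut-1-en-1-yl]phenyl}-3-(4-acetoxyphenyl)prop-2-en-1-one, via allylic hydroperoxide 21 (not isolated)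
Conditions: O2, tetraphenylporphyrin (cat.), hν (> 500 nm), CH2Cl2, 0 °C; then PPh3, 0 °C → rt
Reagents that add atoms: oxygen, O=O
Why: The Schenck ene reaction of singlet oxygen takes a benzylic hydrogen of the electron-rich trisubstituted alkene (enone and aryl acetates are inert) to give the E tertiary allylic hydroperoxide, which PPh3 reduces to the alcohol; any secondary regioisomer converges on the same diene in step 15.

**Step 15**
Reactants: 22 tertiary allylic alcohol
Product: 23 (E)-1-{2,4-diacetoxy-3-[(E)-3-methylbuta-1,3-dien-1-yl]phenyl}-3-(4-acetoxyphenyl)prop-2-en-1-one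
Conditions: Martin sulfurane (Ph2S[OC(CF3)2Ph]2), CH2Cl2, 0 °C → rt; used at once
Reagents that add atoms: none
Why: Sulfurane-mediated dehydration of the tertiary alcohol under neutral conditions removes a methyl hydrogen and gives the conjugated E-diene without touching the acetates.

**Step 16**
Reactants: 13 dienophile triacetate; 23 diene triacetate
Product: 24 (E)-1-{2,4-diacetoxy-3-[(1S,5S,6R)-6-[4-acetoxy-2-hydroxy-3-(3-methylbut-2-en-1-yl)benzoyl]-5-(2,4-diacetoxyphenyl)-3-methylcyclohex-2-en-1-yl]phenyl}-3-(4-acetoxyphenyl)prop-2-en-1-one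
Conditions: VANOL (the enantiomer that delivers the 1S,5S,6R adduct), BH3·THF, AcOH (1.2 equiv each), THF, rt, then evaporate; then 13, 23 (1.3 equiv), PhCF3, 4 Å MS, rt; chromatography to remove the exo isomer
Reagents that add atoms: none
Why: In this Diels–Alder reaction the chiral VANOL borate activates the 2-hydroxyaryl ketone of 13 and blocks one enone face; the endo approach of the E-diene sets C1-aryl and C6-aroyl cis, the E-enone keeps C5-aryl and C6-aroyl trans, and the ligand fixes the absolute sense as 1S,5S,6R.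

**Step 17**
Reactants: 24 hexaacetate adduct
Product: 25 target, (E)-1-{2,4-dihydroxy-3-[(1S,5S,6R)-6-[2,4-dihydroxy-3-(3-methylbut-2-en-1-yl)benzoyl]-5-(2,4-dihydroxyphenyl)-3-methylcyclohex-2-en-1-yl]phenyl}-3-(4-hydroxyphenyl)prop-2-en-1-one
Conditions: K2CO3 (20 mol %), MeOH, 0 °C → rt, Ar; pH 5 buffer
Reagents that add atoms: none
Why: Base-catalysed transesterification (methanolysis) cleaves the six aryl acetates under conditions too mild to epimerise C6 next to the ketone or to cyclise the chalcone.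

**Compound list**
1 | resorcinol (benzene-1,3-diol) | Oc1cccc(O)c1 | starting material
2 | 1,3-bis(methoxymethoxy)benzene | COCOc1cccc(OCOC)c1 | intermediate
3 | prenyl bromide (1-bromo-3-methylbut-2-ene) | CC(C)=CCBr | starting material
4 | [2,6-bis(methoxymethoxy)phenyl]lithium (formed in the flask) | [Li]c1c(OCOC)cccc1OCOC | intermediate
5 | 1,3-bis(methoxymethoxy)-2-(3-methylbut-2-en-1-yl)benzene | COCOc1cccc(OCOC)c1CC=C(C)C | intermediate
6 | [2,4-bis(methoxymethoxy)-3-(3-methylbut-2-en-1-yl)phenyl]lithium (formed in the flask) | [Li]c1ccc(OCOC)c(CC=C(C)C)c1OCOC | intermediate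
7 | 1-[2,4-bis(methoxymethoxy)-3-(3-methylbut-2-en-1-yl)phenyl]ethan-1-one | CC(=O)c1ccc(OCOC)c(CC=C(C)C)c1OCOC | intermediate
8 | N-[(2,4-dihydroxyphenyl)methylidene]-N-methylmethanaminium chloride (formed in the flask) | C[N+](C)=Cc1ccc(O)cc1O.[Cl-] | intermediate
9 | 2,4-dihydroxybenzaldehyde | O=Cc1ccc(O)cc1O | intermediate
10 | 2,4-bis(methoxymethoxy)benzaldehyde | COCOc1ccc(C=O)c(OCOC)c1 | intermediate
11 | (E)-1-[2,4-bis(methoxymethoxy)-3-(3-methylbut-2-en-1-yl)phenyl]-3-[2,4-bis(methoxymethoxy)phenyl]prop-2-en-1-one | COCOc1ccc(/C=C/C(=O)c2ccc(OCOC)c(CC=C(C)C)c2OCOC)c(OCOC)c1 | intermediate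
12 | morachalcone A, (E)-1-[2,4-dihydroxy-3-(3-methylbut-2-en-1-yl)phenyl]-3-(2,4-dihydroxyphenyl)prop-2-en-1-one | CC(C)=CCc1c(O)ccc(C(=O)/C=C/c2ccc(O)cc2O)c1O | intermediate
13 | (E)-1-[4-acetoxy-2-hydroxy-3-(3-methylbut-2-en-1-yl)phenyl]-3-(2,4-diacetoxyphenyl)prop-2-en-1-one | CC(C)=CCc1c(OC(C)=O)ccc(C(=O)/C=C/c2ccc(OC(C)=O)cc2OC(C)=O)c1O | intermediate
14 | 4-bromophenol | Oc1ccc(Br)cc1 | starting material
15 | 1-bromo-4-(methoxymethoxy)benzene | COCOc1ccc(Br)cc1 | intermediate
16 | [4-(methoxymethoxy)phenyl]lithium (formed in the flask) | [Li]c1ccc(OCOC)cc1 | intermediate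
17 | 4-(methoxymethoxy)benzaldehyde | COCOc1ccc(C=O)cc1 | intermediate
18 | (E)-1-[2,4-bis(methoxymethoxy)-3-(3-methylbut-2-en-1-yl)phenyl]-3-[4-(methoxymethoxy)phenyl]prop-2-en-1-one | COCOc1ccc(/C=C/C(=O)c2ccc(OCOC)c(CC=C(C)C)c2OCOC)cc1 | intermediate
19 | isobavachalcone, (E)-1-[2,4-dihydroxy-3-(3-methylbut-2-en-1-yl)phenyl]-3-(4-hydroxyphenyl)prop-2-en-1-one | CC(C)=CCc1c(O)ccc(C(=O)/C=C/c2ccc(O)cc2)c1O | intermediate
20 | (E)-1-[2,4-diacetoxy-3-(3-methylbut-2-en-1-yl)phenyl]-3-(4-acetoxyphenyl)prop-2-en-1-one | CC(C)=CCc1c(OC(C)=O)ccc(C(=O)/C=C/c2ccc(OC(C)=O)cc2)c1OC(C)=O | intermediate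
21 | (E)-1-{2,4-diacetoxy-3-[(E)-3-hydroperoxy-3-methylbut-1-en-1-yl]phenyl}-3-(4-acetoxyphenyl)prop-2-en-1-one (formed in the flask) | CC(C)(OO)/C=C/c1c(OC(C)=O)ccc(C(=O)/C=C/c2ccc(OC(C)=O)cc2)c1OC(C)=O | intermediate
22 | (E)-1-{2,4-diacetoxy-3-[(E)-3-hydroxy-3-methylbut-1-en-1-yl]phenyl}-3-(4-acetoxyphenyl)prop-2-en-1-one | CC(C)(O)/C=C/c1c(OC(C)=O)ccc(C(=O)/C=C/c2ccc(OC(C)=O)cc2)c1OC(C)=O | intermediate
23 | (E)-1-{2,4-diacetoxy-3-[(E)-3-methylbuta-1,3-dien-1-yl]phenyl}-3-(4-acetoxyphenyl)prop-2-en-1-one | C=C(C)/C=C/c1c(OC(C)=O)ccc(C(=O)/C=C/c2ccc(OC(C)=O)cc2)c1OC(C)=O | intermediate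
24 | (1S,5S,6R) endo hexaacetate adduct (full name in step 16; C1-aryl and C6-aroyl cis, C5-aryl and C6-aroyl trans) | CC(C)=CCc1c(OC(C)=O)ccc(C(=O)[C@H]2[C@@H](c3c(OC(C)=O)ccc(C(=O)/C=C/c4ccc(OC(C)=O)cc4)c3OC(C)=O)C=C(C)C[C@@H]2c2ccc(OC(C)=O)cc2OC(C)=O)c1O | intermediate
25 | (E)-1-{2,4-dihydroxy-3-[(1S,5S,6R)-6-[2,4-dihydroxy-3-(3-methylbut-2-en-1-yl)benzoyl]-5-(2,4-dihydroxyphenyl)-3-methylcyclohex-2-en-1-yl]phenyl}-3-(4-hydroxyphenyl)prop-2-en-1-one | CC(C)=CCc1c(O)ccc(C(=O)[C@H]2[C@@H](c3c(O)ccc(C(=O)/C=C/c4ccc(O)cc4)c3O)C=C(C)C[C@@H]2c2ccc(O)cc2O)c1O | target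

**Totals**
Total step count: 17.
Longest linear sequence: 10 steps (1 → 2 → 5 → 7 → 18 → 19 → 20 → 22 → 23 → 24 → 25).

**Three steps most likely to fail**

Step 16 (Diels–Alder). The endo/exo ratio may be near 1:1, the enantiomeric excess may be low, and diene 23 polymerises easily. The fallback sets out from 13 and 23 and gives up reagent control of absolute configuration. The cycloaddition is run with zerovalent silver nanoparticles on silica (Ag/SiO2) in CH2Cl2 at 50 °C, which gives the endo adduct as a racemate, that is 24 together with its mirror-image (1R,5R,6S) hexaacetate F1. Preparative HPLC on a chiral amylose phase separates the two, and the fallback comes back to the route at 24.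

Step 3 (second ortho-metalation). Deprotonation of the benzylic/allylic prenyl CH2 of 5 may compete with ring lithiation. The fallback sets out from 1 and uses electrophilic substitution in place of metalation. Nencki acylation (AcOH, ZnCl2, 140 °C) gives 2,4-dihydroxyacetophenone F2. C-prenylation of its phenoxide with 3 in aqueous KOH at 0 °C → rt gives 1-[2,4-dihydroxy-3-(3-methylbut-2-en-1-yl)phenyl]ethan-1-one F3 in modest yield, after chromatographic removal of the 5-prenyl and O-prenyl isomers. Bis-MOM protection (NaH, MOMCl, DMF) comes back to the route at 7.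

Step 14 (Schenck ene reaction). Regioselectivity may be poor, and the chalcone may photoisomerise or over-oxidise. The fallback sets out from 20 and replaces photooxygenation by ionic selenium chemistry. Hydroxyselenation with PhSeCl in MeCN/H2O adds PhSe to the secondary carbon and OH to the tertiary carbon to give the β-hydroxy selenide F4 (racemic at the selenium-bearing carbon). Oxidation with H2O2 in THF at 0 °C gives the selenoxide F5, whose syn-elimination can only take a benzylic hydrogen and delivers the E allylic alcohol, coming back to the route at 22.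

**Further compounds**
F1 | step 16 | (1R,5R,6S) enantiomer of hexaacetate 24 | CC(C)=CCc1c(OC(C)=O)ccc(C(=O)[C@@H]2[C@H](c3c(OC(C)=O)ccc(C(=O)/C=C/c4ccc(OC(C)=O)cc4)c3OC(C)=O)C=C(C)C[C@H]2c2ccc(OC(C)=O)cc2OC(C)=O)c1O
F2 | step 3 | 2,4-dihydroxyacetophenone | CC(=O)c1ccc(O)cc1O
F3 | step 3 | 1-[2,4-dihydroxy-3-(3-methylbut-2-en-1-yl)phenyl]ethan-1-one | CC(=O)c1ccc(O)c(CC=C(C)C)c1O
F4 | step 14 | (E)-1-{2,4-diacetoxy-3-[3-hydroxy-3-methyl-2-(phenylselanyl)butyl]phenyl}-3-(4-acetoxyphenyl)prop-2-en-1-one | CC(C)(O)C(Cc1c(OC(C)=O)ccc(C(=O)/C=C/c2ccc(OC(C)=O)cc2)c1OC(C)=O)[Se]c1ccccc1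
F5 | step 14 | (E)-1-{2,4-diacetoxy-3-[3-hydroxy-3-methyl-2-(phenylseleninyl)butyl]phenyl}-3-(4-acetoxyphenyl)prop-2-en-1-one | CC(C)(O)C(Cc1c(OC(C)=O)ccc(C(=O)/C=C/c2ccc(OC(C)=O)cc2)c1OC(C)=O)[Se](=O)c1ccccc1
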